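A one-step world would make target in proportion to the reagent charged, so one count per time would serve every charge.

| flask | substrate | reagent in the second phase | remark | time | volume of the second phase over the first |
|---|---|---|---|---|---|
| summer | 0.050 M | 0.030 M | run made earlier |  |  |
| dawn | 0.050 M | 0.045 M | run made earlier |  |  |
| noon | 0.075 M | 0.060 M | run made earlier |  |  |
| flask | 0.050 M | 0.0600 M |  | 5.0 min | 1.0 |

| run | time / min | target / % | substrate / % |
|---|---|---|---|
| summer | 1.33 | 2.0 | 97.6 |
| summer | 2.50 | 5.0 | 95.0 |
| summer | 4.00 | 8.8 | 90.7 |
| summer | 5.00 | 11.4 | 87.3 |
| summer | 6.00 | 12.7 | 84.6 |
| dawn | 0.500 | 0.4 | 99.6 |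
| dawn | 1.50 | 3.0 | 97.0 |
| dawn | 3.00 | 8.8 | 89.4 |
| dawn | 4.00 | 12.7 | 86.1 |
| dawn | 6.00 | 17.7 | 78.4 |
| noon | 0.500 | 0.3 | 99.3 |
| noon | 0.833 | 1.6 | 98.4 |
| noon | 1.50 | 4.5 | 95.6 |
| noon | 3.00 | 10.2 | 88.4 |
| noon | 6.00 | 18.8 | 76.7 |

(readings scatter by 0.3 percentage points)

- in the second phase: reagent in the second phase; everything else is in the first
- charges count per volume of the first phase; a concentration in a rate is the amount of a species over the volume of its own phase; every rate counts per litre of the first phase
- the earlier runs were read with a standard deviation of 0.3 percentage points
- the earlier runs hold the two phases in the same ratio of volumes as the flask asked about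

- oak: doubling the transfer coefficient of the reagent in the second phase, all else as stated
- larch: doubling the amount of reagent in the second phase, all else as stated

- target at 5.0 min, in percent of the substrate charged
- the change that raises the amount of target at 5.0 min, in percent of the substrate charged most ("none" if none brings more than 2 percentage points) (oak / larch / none)
- amount of target at 5.0 min, in percent of the substrate charged, after larch

1. Count turnovers. The summer run at 5.00 min reads 0.190 as n, the turnover count: moles of target made by that time per mole of reagent charged in the second phase.

2. Holding n, the flask with twice the summer charge would give 22.8% of target.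

3. That step is the weak link. Taken midway between its readings at 4.00 min and 6.00 min, the dawn run gives n = 0.169, lower than summer, so n falls as the charge rises.

4. Reforged, with the fall carried as a power of the charge, each doubling multiplies n by f = 0.818. The flask then has n = 0.155, which is 18.6% of target.

5. One more factor f gives 30.5% after larch, a gain of 12 percentage points, larger than the margin. No run varies transfer, so this count gives no figure for oak.

The forecast, holding that “transfer and reaction are mixed”, stood at 20.5%, larch and 35%.

The flask gives 18.7% against the 18.6% reckoned here. The better change is larch, worth 7.5 points against 4.3 points for oak, and it reaches 26.2% against the 30.5% reckoned here.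

    reagent in the reaction phase → decomposed reagent (k = 0.0510 /min)
    reagent in the reaction phase + target → over-reacted product (k = 12.0 /M/min)
    substrate + reagent in the reaction phase → target (k = 7.10 /M/min)
    reagent in the reaction phase ⇌ reagent in the second phase, rate k4*([reagent in the reaction phase] - [reagent in the second phase]/K4) per volume of the first phase (partition coefficient = 1.30, kL = 0.180 /min)

The flask's turnover count comes to 0.156 at 5.0 min, lower than the 0.190 of summer. The drag on the way of reagent from the second phase across to the reaction phase, together with the length of the run, is part of what holds it down: the same flask with that drag taken away holds 27.0% of target instead of 18.7%, so n = 0.225, and the flask as it stands, read at 50.0 min, holds 26.2%. After larch, the flask stands at n = 0.109.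

Readings and results were generated by integration for substances that don't exist; noise was put on by code.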